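## Retrosynthetic overview

1. Target 31 ⇒ ester bond between the hindered 3α-OH of the bis-silylated core 23 and (2E,4E,6S)-6-methylocta-2,4-dienoic acid 28 (from (S)-2-methylbutan-1-ol by a vinylogous Horner–Wadsworth–Emmons reaction).
2. Core 23 ⇒ diosphenol by α'-hydroxylation/oxidation of the ring B enone; 2β-OH/3α-OH by trans-diaxial opening of a 2α,3α-epoxide made from the Δ2 alkene 14 through a bromohydrin.
3. 14 ⇒ C4 ketone of (S)-Wieland–Miescher ketone 5: enol triflate/methyl coupling, hydroboration (sets 4α-Me cis to the C5 methyl), oxidation, Δ2 enol triflate reduction; the enone is masked as a dithiolane.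
4. 5 ⇒ key C–C bond: intermolecular Michael addition of 2-methylcyclohexane-1,3-dione 1 to methyl vinyl ketone 2, then L-proline aldol condensation.
5. Ring order: ring A is the carbocycle of 1; ring B is closed second by the aldol condensation.

Convention: eremophilane numbering for the core (ring A = C1–C5, C10; ring B = C5–C10; methyl groups on C4 and C5); α is the face of the C5 methyl, β the opposite face. From 10 onward every core compound carries the 4α- and 5α-methyl groups.
Assumption: the 7-hydroxy-6,9-dien-8-one drawn in the target SMILES is the stable tautomer of the 7,8-dione, so the dione formed in step 13 enolises to it spontaneously.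

## Route

Step 1
Reactants: 1 2-methylcyclohexane-1,3-dione; 2 methyl vinyl ketone
Product: 3 2-methyl-2-(3-oxobutyl)cyclohexane-1,3-dione
Conditions: H2O, AcOH (cat.), hydroquinone (cat.), 75 °C
Reagents that add atoms: none
Why: Intermolecular Michael addition of the enolised 1,3-dione to the enone joins the two fragments at the future C5–C6 bond and creates the quaternary carbon; 3 is achiral, so nothing needs controlling yet.

Step 2
Reactants: 3 2-methyl-2-(3-oxobutyl)cyclohexane-1,3-dione
Product: 5 (S)-Wieland–Miescher ketone, via cis-fused ketol 4 (not isolated)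
Conditions: L-proline (5 mol%), DMSO, 25 °C, 5 d; recrystallisation (Et2O/hexane) to >99% ee
Reagents that add atoms: none
Why: Hajos–Parrish–Eder–Sauer–Wiechert aldol condensation closes ring B: the proline enamine of the methyl ketone attacks one of the two enantiotopic ring carbonyls in a hydrogen-bonded chair transition state, ketol 4 dehydrates, and L-proline gives the (S)-enedione (about 70% ee before recrystallisation), which fixes C5.

Step 3
Reactants: 5 (S)-Wieland–Miescher ketone
Product: 6 4-oxo-9-ene 8-dithiolane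
Conditions: HSCH2CH2SH (1.05 equiv), p-TsOH·H2O (0.1 equiv), AcOH, 25 °C
Reagents that add atoms: ethane-1,2-dithiol SCCS
Why: Chemoselective thioketalisation: under these conditions the conjugated carbonyl reacts faster than the neopentyl C4 ketone, and the double bond stays at C9=C10.

Step 4
Reactants: 6 4-oxo-9-ene 8-dithiolane
Product: 7 4-triflyloxy-3,9-diene 8-dithiolane
Conditions: KN(SiMe3)2, THF, −78 °C; PhNTf2, −78 → 0 °C
Reagents that add atoms: N-phenylbis(trifluoromethanesulfonimide) O=S(=O)(N(c1ccccc1)S(=O)(=O)C(F)(F)F)C(F)(F)F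
Why: Enolate O-triflation; the ketone can enolise only toward C3 because C5 is quaternary.

Step 5
Reactants: 7 4-triflyloxy-3,9-diene 8-dithiolane
Product: 8 4-methyl-3,9-diene 8-dithiolane
Conditions: MeMgBr, Fe(acac)3 (5 mol%), THF/NMP, −30 → 0 °C
Reagents that add atoms: methylmagnesium bromide C[Mg]Br
Why: Iron-catalysed Kumada-type cross-coupling of an alkenyl triflate with a methyl Grignard reagent is fast at low temperature and tolerates the thioketal.

Step 6
Reactants: 8 4-methyl-3,9-diene 8-dithiolane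
Product: 10 3β-hydroxy-4α-methyl-9-ene 8-dithiolane, via 3β-alkylborane 9 (not isolated)
Conditions: BH3·THF (1.2 equiv), THF, 0 → 25 °C; then 3 M NaOH, 30% H2O2, 0 °C
Reagents that add atoms: hydrogen peroxide OO
Why: Hydroboration–oxidation: borane adds syn to the more accessible C3=C4 bond from the β face, opposite the adjacent axial C5 methyl, with boron at C3, so hydrogen enters C4 from β and the methyl-bearing centre becomes 4α (cis to the C5 methyl); C9=C10 is shielded by the spiro-dithiolane and the quaternary carbon.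

Step 7
Reactants: 10 3β-hydroxy-4α-methyl-9-ene 8-dithiolane
Product: 11 4α-methyl-3-oxo-9-ene 8-dithiolane
Conditions: (COCl)2, DMSO, CH2Cl2, −78 °C; Et3N, −78 → −20 °C
Reagents that add atoms: none
Why: Swern oxidation leaves the thioketal alone and, being cold and brief in base, does not epimerise the 4α-methyl centre.

Step 8
Reactants: 11 4α-methyl-3-oxo-9-ene 8-dithiolane
Product: 12 4α-methyl-3-triflyloxy-2,9-diene 8-dithiolane
Conditions: LiN(iPr)2, THF, −78 °C; PhNTf2, −78 → 0 °C
Reagents that add atoms: N-phenylbis(trifluoromethanesulfonimide) O=S(=O)(N(c1ccccc1)S(=O)(=O)C(F)(F)F)C(F)(F)F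
Why: Kinetic deprotonation takes place at the unhindered C2 methylene and not at the tertiary C4–H, and O-triflation fixes the future alkene at C2=C3 without touching C4.

Step 9
Reactants: 12 4α-methyl-3-triflyloxy-2,9-diene 8-dithiolane
Product: 13 4α-methyl-2,9-diene 8-dithiolane
Conditions: Pd(OAc)2 (5 mol%), PPh3 (10 mol%), HCO2H, Bu3N, DMF, 60 °C
Reagents that add atoms: none
Why: Palladium-catalysed formate reduction of an alkenyl triflate (Cacchi reduction) replaces OTf by H without moving the double bond.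

Step 10
Reactants: 13 4α-methyl-2,9-diene 8-dithiolane
Product: 14 4α,5α-dimethyl-2,9-dien-8-one
Conditions: MeI (excess), CaCO3, MeCN/H2O 4:1, 45 °C
Reagents that add atoms: water O
Why: Alkylative thioketal hydrolysis (S-methylation, then water) releases the enone under nearly neutral conditions that do not isomerise the skipped diene.

Step 11
Reactants: 14 4α,5α-dimethyl-2,9-dien-8-one
Product: 16 2α,3α-epoxy-9-en-8-one, via trans-bromohydrin 15 (not isolated)
Conditions: NBS, THF/H2O 3:1, 0 °C, dark; then K2CO3, MeOH, 0 °C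
Reagents that add atoms: N-bromosuccinimide O=C1CCC(=O)N1Br; water O
Why: Bromohydrin formation and ring closure: Br+ adds to the isolated Δ2 bond from the β face (anti to both methyl groups), water opens the bromonium ion anti from the α face, and base closes either regioisomeric trans-bromohydrin to the same 2α,3α-epoxide, the one a peracid would not give.

Step 12
Reactants: 16 2α,3α-epoxy-9-en-8-one
Product: 19 2α,3α-epoxy-7β-hydroxy-9-en-8-one, via silyl dienol ether 17 (not isolated), via 7β-silyloxy ketone 18 (not isolated)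
Conditions: LiN(iPr)2, THF, −78 °C, then Me3SiCl; mCPBA, NaHCO3, CH2Cl2, −20 → 0 °C; citric acid, MeOH, 25 °C
Reagents that add atoms: chlorotrimethylsilane C[Si](C)(C)Cl; mCPBA OOC(=O)c1cccc(Cl)c1
Why: Rubottom oxidation: kinetic α'-deprotonation at C7 gives the cross-conjugated silyl dienol ether, whose electron-rich C7=C8 bond is oxidised by the peracid (mainly anti to the C5 methyl) and rearranges to the α'-silyloxy enone; the C7 configuration is erased in step 13.

Step 13
Reactants: 19 2α,3α-epoxy-7β-hydroxy-9-en-8-one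
Product: 21 2α,3α-epoxy-7-hydroxy-6,9-dien-8-one, via 7,8-diketone 20 (not isolated)
Conditions: Dess–Martin periodinane, CH2Cl2, 0 → 25 °C
Reagents that add atoms: none
Why: Dess–Martin oxidation of the only free hydroxyl gives the 1,2-diketone, which enolises toward C6 to the conjugated, hydrogen-bonded diosphenol.

Step 14
Reactants: 21 2α,3α-epoxy-7-hydroxy-6,9-dien-8-one
Product: 22 2β,3α,7-trihydroxy-6,9-dien-8-one
Conditions: 0.5 M aq. HClO4, THF, 25 °C
Reagents that add atoms: water O
Why: Acid-catalysed trans-diaxial epoxide opening (Fürst–Plattner rule): water attacks C2 from the β face, which is both the axial trajectory and the carbon remote from the C4 methyl, so the C3 oxygen stays α and the new C2 hydroxyl is β.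

Step 15
Reactants: 22 2β,3α,7-trihydroxy-6,9-dien-8-one
Product: 23 2β,7-bis(tert-butyldimethylsilyloxy)-3α-hydroxy-6,9-dien-8-one
Conditions: TBSCl (2.3 equiv), imidazole, DMF, 0 → 25 °C
Reagents that add atoms: tert-butyldimethylsilyl chloride CC(C)(C)[Si](C)(C)Cl
Why: Sterically selective silylation: the acidic enol OH and the unhindered 2β-OH react, whereas the 3α-OH, syn-axial to the C5 methyl and flanked by the C4 methyl, does not.

Step 16
Reactants: 24 (S)-2-methylbutan-1-ol
Product: 25 (S)-2-methylbutanal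
Conditions: 2,2,6,6-tetramethylpiperidin-1-oxyl (1 mol%), KBr (10 mol%), aq. NaOCl (pH 9.5), CH2Cl2, 0 °C; used at once
Reagents that add atoms: none
Why: Anelli oxidation (oxoammonium/hypochlorite) stops at the aldehyde and does not racemise the α-stereocentre at 0 °C.

Step 17
Reactants: 25 (S)-2-methylbutanal; 26 triethyl (E)-4-phosphonocrotonate
Product: 27 ethyl (2E,4E,6S)-6-methylocta-2,4-dienoate
Conditions: LiN(SiMe3)2, THF, −78 → 0 °C (aldehyde added to the preformed anion)
Reagents that add atoms: none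
Why: Vinylogous Horner–Wadsworth–Emmons olefination gives the (2E,4E)-dienoate, and adding the aldehyde to the phosphonate anion at −78 °C avoids enolisation of the α-stereocentre.

Step 18
Reactants: 27 ethyl (2E,4E,6S)-6-methylocta-2,4-dienoate
Product: 28 (2E,4E,6S)-6-methylocta-2,4-dienoic acid
Conditions: LiOH·H2O, THF/MeOH/H2O, 25 °C; then 1 M HCl
Reagents that add atoms: lithium hydroxide [Li+].[OH-]
Why: Saponification; the stereocentre is remote from the carboxylate and is not affected.

Step 19
Reactants: 23 2β,7-bis(tert-butyldimethylsilyloxy)-3α-hydroxy-6,9-dien-8-one; 28 (2E,4E,6S)-6-methylocta-2,4-dienoic acid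
Product: 30 2β,7-bis(tert-butyldimethylsilyloxy)-3α-dienoyloxy-6,9-dien-8-one, via mixed anhydride 29 (not isolated)
Conditions: 2,4,6-Cl3C6H2COCl, Et3N, toluene, 25 °C; then 23, 4-(dimethylamino)pyridine, toluene, 50 °C
Reagents that add atoms: 2,4,6-trichlorobenzoyl chloride O=C(Cl)c1c(Cl)cc(Cl)cc1Cl
Why: Yamaguchi esterification: the mixed anhydride and 4-(dimethylamino)pyridine give a highly reactive acylpyridinium that acylates the hindered axial 3α-hydroxyl with retention at C3.

Step 20
Reactants: 30 2β,7-bis(tert-butyldimethylsilyloxy)-3α-dienoyloxy-6,9-dien-8-one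
Product: 31 Septeremophilane G
Conditions: HF·pyridine, pyridine, THF, 0 → 25 °C
Reagents that add atoms: none
Why: Fluoride-mediated desilylation removes both silyl groups under buffered conditions that leave the dienoate and the diosphenol intact, and acyl migration is not possible across the trans-diaxial diol.

## Compound list

1 | 2-methylcyclohexane-1,3-dione | CC1C(=O)CCCC1=O | starting material
2 | methyl vinyl ketone | CC(=O)C=C | starting material
3 | 2-methyl-2-(3-oxobutyl)cyclohexane-1,3-dione | CC(=O)CCC1(C)C(=O)CCCC1=O | intermediate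
4 | cis-fused ketol (10-hydroxy-5-methyl-decalin-4,8-dione, OH cis to CH3) | C1CC[C@]2(O)CC(=O)CC[C@]2(C)C1=O | intermediate
5 | (S)-Wieland–Miescher ketone, (S)-8a-methyl-3,4,8,8a-tetrahydronaphthalene-1,6(2H,7H)-dione | C[C@]12CCC(=O)C=C1CCCC2=O | intermediate
6 | 4-oxo-9-ene 8-dithiolane (enone carbonyl of 5 as spiro-1,3-dithiolane) | C1CCC2=CC3(SCCS3)CC[C@]2(C)C1=O | intermediate
7 | 4-triflyloxy-3,9-diene 8-dithiolane | C1CC2=CC3(SCCS3)CC[C@]2(C)C(OS(=O)(=O)C(F)(F)F)=C1 | intermediate
8 | 4-methyl-3,9-diene 8-dithiolane | C1CC2=CC3(SCCS3)CC[C@]2(C)C(C)=C1 | intermediate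
9 | 3β-boryl-4α-methyl-9-ene 8-dithiolane (monoalkylborane) | B[C@@H]1CCC2=CC3(SCCS3)CC[C@]2(C)[C@H]1C | intermediate
10 | 3β-hydroxy-4α-methyl-9-ene 8-dithiolane | O[C@@H]1CCC2=CC3(SCCS3)CC[C@]2(C)[C@H]1C | intermediate
11 | 4α-methyl-3-oxo-9-ene 8-dithiolane | O=C1CCC2=CC3(SCCS3)CC[C@]2(C)[C@H]1C | intermediate
12 | 4α-methyl-3-triflyloxy-2,9-diene 8-dithiolane | FC(F)(F)S(=O)(=O)OC1=CCC2=CC3(SCCS3)CC[C@]2(C)[C@H]1C | intermediate
13 | 4α-methyl-2,9-diene 8-dithiolane | C1=CCC2=CC3(SCCS3)CC[C@]2(C)[C@H]1C | intermediate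
14 | 4α,5α-dimethyl-2,9-dien-8-one (11,12,13-trinoreremophila-2,9-dien-8-one) | C1=CCC2=CC(=O)CC[C@]2(C)[C@H]1C | intermediate
15 | 2β-bromo-3α-hydroxy-9-en-8-one | O[C@H]1[C@H](Br)CC2=CC(=O)CC[C@]2(C)[C@H]1C | intermediate
16 | 2α,3α-epoxy-9-en-8-one | O1[C@H]2[C@@H]1CC3=CC(=O)CC[C@]3(C)[C@H]2C | intermediate
17 | 2α,3α-epoxy-8-(trimethylsilyloxy)-7,9-diene | O1[C@H]2[C@@H]1CC3=CC(O[Si](C)(C)C)=CC[C@]3(C)[C@H]2C | intermediate
18 | 2α,3α-epoxy-7β-(trimethylsilyloxy)-9-en-8-one | O1[C@H]2[C@@H]1CC3=CC(=O)[C@H](O[Si](C)(C)C)C[C@]3(C)[C@H]2C | intermediate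
19 | 2α,3α-epoxy-7β-hydroxy-9-en-8-one | O1[C@H]2[C@@H]1CC3=CC(=O)[C@H](O)C[C@]3(C)[C@H]2C | intermediate
20 | 2α,3α-epoxy-9-ene-7,8-dione | O1[C@H]2[C@@H]1CC3=CC(=O)C(=O)C[C@]3(C)[C@H]2C | intermediate
21 | 2α,3α-epoxy-7-hydroxy-6,9-dien-8-one | O1[C@H]2[C@@H]1CC3=CC(=O)C(O)=C[C@]3(C)[C@H]2C | intermediate
22 | 2β,3α,7-trihydroxy-6,9-dien-8-one | O[C@H]1[C@H](O)CC2=CC(=O)C(O)=C[C@]2(C)[C@H]1C | intermediate
23 | 2β,7-bis(tert-butyldimethylsilyloxy)-3α-hydroxy-6,9-dien-8-one | O[C@H]1[C@H](O[Si](C)(C)C(C)(C)C)CC2=CC(=O)C(O[Si](C)(C)C(C)(C)C)=C[C@]2(C)[C@H]1C | intermediate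
24 | (S)-2-methylbutan-1-ol | CC[C@H](C)CO | starting material
25 | (S)-2-methylbutanal | CC[C@H](C)C=O | intermediate
26 | triethyl (E)-4-phosphonocrotonate | CCOC(=O)/C=C/CP(=O)(OCC)OCC | starting material
27 | ethyl (2E,4E,6S)-6-methylocta-2,4-dienoate | CC[C@H](C)/C=C/C=C/C(=O)OCC | intermediate
28 | (2E,4E,6S)-6-methylocta-2,4-dienoic acid | CC[C@H](C)/C=C/C=C/C(=O)O | intermediate
29 | mixed anhydride of 28 with 2,4,6-trichlorobenzoic acid | CC[C@H](C)/C=C/C=C/C(=O)OC(=O)c1c(Cl)cc(Cl)cc1Cl | intermediate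
30 | 2β,7-bis(tert-butyldimethylsilyloxy)-3α-[(2E,4E,6S)-6-methylocta-2,4-dienoyloxy]-6,9-dien-8-one | CC[C@H](C)/C=C/C=C/C(=O)O[C@H]1[C@H](O[Si](C)(C)C(C)(C)C)CC2=CC(=O)C(O[Si](C)(C)C(C)(C)C)=C[C@]2(C)[C@H]1C | intermediate
31 | Septeremophilane G, (2R,3R,4R,5S)-2,7-dihydroxy-8-oxo-11,12,13-trinoreremophila-6,9-dien-3-yl (2E,4E,6S)-6-methylocta-2,4-dienoate | CC[C@H](C)/C=C/C=C/C(=O)O[C@H]1[C@H](O)CC2=CC(=O)C(O)=C[C@]2(C)[C@H]1C | target

## Step count and risks

Total: 20 steps. Longest linear sequence: 17 steps (steps 1–15, 19, 20); the acid 28 takes 3 steps (16–18).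

The three steps most likely to fail:

(a) Step 11, epoxide on the hindered face. The risk is imperfect face selectivity of bromonium formation and elimination of HBr from the δ-bromo enone in base. The fallback sets out from ketone 11 and comes back at epoxide 16, placing both oxygens at the ketone stage instead of on an alkene. KN(SiMe3)2 at −78 °C followed by 2-(phenylsulfonyl)-3-phenyloxaziridine hydroxylates the Δ2 enolate by axial attack from the β face and gives the 2β-hydroxy-3-ketone F1. Me4NBH(OAc)3 in MeCN/AcOH at −20 °C delivers hydride from the hydroxyl-bearing β face (the α face is also blocked by the C5 methyl) and gives the 2β,3α-diol F2. MeI/CaCO3 in aqueous MeCN unmasks the enone to give the diol enone F3. MsCl with 2,4,6-collidine at −20 °C sulfonylates only the unhindered 2β-hydroxyl to give the hydroxy mesylate F4, and K2CO3 in MeOH closes this trans-diaxial pair to 16.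

(b) Step 12, strong base on the epoxy enone. The C1 hydrogens are γ to the carbonyl and β to the epoxide, so any equilibration of the kinetic enolate opens the epoxide by vinylogous elimination. The fallback sets out from dienone 14 and comes back at 19, oxidising C7 without base and before the epoxide exists. Mn(OAc)3 in refluxing benzene gives the 7β-acetoxy dienone F5 by α'-acetoxylation. NBS in aqueous THF then gives the bromohydrin acetate F6 (not isolated), and K2CO3 in MeOH at 0 °C both closes the 2α,3α-epoxide and methanolyses the acetate to give 19.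

(c) Step 19, acylation of a hydroxyl that is syn-axial to the C5 methyl. The fallback sets out from alcohol 23 (and aldehyde 25) and comes back at ester 30, building the dienoate on the alcohol instead of transferring it whole. Diethylphosphonoacetic acid with DCC, a small ketene-like acyl donor, gives the phosphonoacetate F7. Aldehyde 25 and Ph3P=CHCHO in toluene give (S,E)-4-methylhex-2-enal F8. A Masamune–Roush Horner–Wadsworth–Emmons reaction of F7 with F8 (LiCl, iPr2NEt, MeCN) forms the C2'=C3' bond E-selectively and gives 30.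

## Further compounds

F1 | step 11 | 2β-hydroxy-4α-methyl-3-oxo-9-ene 8-dithiolane | O=C1[C@H](O)CC2=CC3(SCCS3)CC[C@]2(C)[C@H]1C
F2 | step 11 | 2β,3α-dihydroxy-4α-methyl-9-ene 8-dithiolane | O[C@H]1[C@H](O)CC2=CC3(SCCS3)CC[C@]2(C)[C@H]1C
F3 | step 11 | 2β,3α-dihydroxy-9-en-8-one | O[C@H]1[C@H](O)CC2=CC(=O)CC[C@]2(C)[C@H]1C
F4 | step 11 | 3α-hydroxy-2β-(methanesulfonyloxy)-9-en-8-one | O[C@H]1[C@H](OS(C)(=O)=O)CC2=CC(=O)CC[C@]2(C)[C@H]1C
F5 | step 12 | 7β-acetoxy-2,9-dien-8-one | C1=CCC2=CC(=O)[C@H](OC(C)=O)C[C@]2(C)[C@H]1C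
F6 | step 12 | 7β-acetoxy-2β-bromo-3α-hydroxy-9-en-8-one | O[C@H]1[C@H](Br)CC2=CC(=O)[C@H](OC(C)=O)C[C@]2(C)[C@H]1C
F7 | step 19 | 2β,7-bis(tert-butyldimethylsilyloxy)-3α-(diethylphosphonoacetoxy)-6,9-dien-8-one | CCOP(=O)(OCC)CC(=O)O[C@H]1[C@H](O[Si](C)(C)C(C)(C)C)CC2=CC(=O)C(O[Si](C)(C)C(C)(C)C)=C[C@]2(C)[C@H]1C
F8 | step 19 | (S,E)-4-methylhex-2-enal | CC[C@H](C)/C=C/C=O
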